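## Structural features

Gnetulin is a 2,3-dihydro-1H-indene. Ring A (the fused benzene, C3a–C4–C5–C6–C7–C7a) carries hydroxyls on C4 and C6 and hydrogens on C5 and C7. Ring B (C1–C2–C3–C3a–C7a) carries an exocyclic (E)-4-hydroxy-3-methoxybenzylidene on C1 (alkene C1=C8, aryl group on the C2 side), a 3,5-dihydroxyphenyl group on C2 and a 4-hydroxy-3-methoxyphenyl group on C3. C2 and C3 are neighbouring stereocentres, both S, with their aryl groups trans; C2 is allylic and benzylic, C3 is doubly benzylic and peri to the C4 hydroxyl. There are six free phenols and two aryl methyl ethers that must outlast whatever unmasks the phenols. The C1=C8 styrene unit is the fragile point: it isomerises under ultraviolet light, and protonation would invite Friedel–Crafts closure by the electron-rich C2 aryl ring. The real difficulty is the crowding of three different aryl groups, two contiguous stereocentres and a geometrically defined trisubstituted alkene on one five-membered ring, together with the meta placement of the two ring A oxygens in a fixed sense relative to C3 and C1. The key step uses this last feature: the C4(OH)–C5(H)–C6(O)–C7(H) sequence between C3a and C7a is what a vinylketene (C4, C7, C7a, C3a) and an oxygenated terminal alkyne (C5, C6) assemble, so ring A can be grown last on a cyclopentene that already holds C2, C3 and C1=C8.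

## Logic of the disconnections

Atom labels are those of the indane of 35 throughout.

35 ⇒ 34 ⇒ 33. Four O–isopropyl bonds (35 from 34) and the O6–silicon bond (34 from 33) are cut. Isopropyl is chosen for the four phenols because BCl3 removes it below 0 °C without touching aryl methyl ethers, so the two methoxy groups of 35 can be present from the first step; the silyl group is the form in which O6 arrives from ring formation. The gain is that no phenol is free before step 11. The demand is that fluoride and a Lewis acid act on a molecule with a protonation-prone C1=C8 alkene, hence buffered fluoride and low temperature.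

33 ⇒ 22 + 28. Ring A is removed by cutting C7–C7a, C6–C7, C4–C5 and C3a–C4. The cut is placed here because the 4-hydroxy/6-silyloxy pattern with hydrogens on C5 and C7 is what the C4/C7/C7a/C3a unit of 22 and the C5/C6 unit of 28 produce, and because C2, C3 and C1=C8 lie outside the reacting array. The gain is a monocyclic five-membered ring and a two-carbon unit in place of a tetrasubstituted benzene fused to a fully substituted ring B. The forward step must generate the ketene from 22 without base, with light that leaves the C1=C8 geometry alone, and must orient 28 so that its CH carbon meets C4.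

28 ⇒ 27 ⇒ 23 + 24. The C5–silicon bond of 27 is cut first, then the O–C6 and O–silicon bonds, leading to 23, one oxygen atom from a peroxide, and 24. The carbon-bound silyl group keeps the acetylide soluble and stable during oxidation. The demand is that its removal spare the oxygen-bound silyl group.

22 ⇒ 20 ⇒ 18. The C7=N2 unit is traced to the methyl group of 20 (diazo transfer), and the C4–C7a bond of 20 to the C7a–O bond of 18 (cross-coupling). This replaces an acyl chloride/diazomethane sequence, in which the diazoalkane can add to the conjugated C3a=C7a bond, by two steps that use neither. The demand is that the amide base take a methyl proton of 20 and not the C3 proton, which is γ to the carbonyl.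

18 ⇒ 14 + 4. The C3–aryl bond and the O–sulfur bond are cut together: conjugate addition of the aryl group of 4 to C3 of 14 produces the enolate exactly at C7a. The second stereocentre, the third aryl group and the handle for C4 thus arrive in one step. The forward step must choose the endocyclic β-carbon C3 over the exocyclic β-carbon C8, approach anti to the C2 aryl group, and avoid proton abstraction at C2.

14 ⇒ 12 ⇒ 10. The C3=C3a alkene of 14 is traced to loss of silanol from 12, and the C1=C8 alkene of 12 to loss of water from 10. Both double bonds arise from oxygen functions whose positions are fixed by the way 10 is assembled, so no regiochemical choice is left to a dehydrogenation or a base-mediated condensation. The demand is that the elimination giving 14, whose C2 hydrogen is γ to a dienone carbonyl, run under acid and not base.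

10 ⇒ 2 + 5 + 6. Two carbon–carbon bonds are cut, C2–aryl and C1–C8. Conjugate addition of the aryl group of 2 to 5, anti to the silyloxy group, sets C2 from a purchased stereocentre, and the resulting enolate is the one needed to bond C1 to the aldehyde carbon of 6. The gain is three simple components and an absolute configuration that does not depend on a catalyst. The demand is that the enolate be trapped cold, before it equilibrates and expels the silyloxy group.

2 ⇒ 1 and 4 ⇒ 3. O–isopropyl bonds are cut (Williamson ether synthesis), leaving purchased bromophenols. The only demand is complete alkylation.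

## Other disconnections considered

Alternative 1: The cut is the C3–C3a bond of ring B. Bromochalcone A1, an α,β-diaryl enone with bromine on the future C3a, would be closed to indanone A2 by an enantioselective reductive Heck reaction. Zerovalent palladium with a chiral bisphosphine (Pd(OAc)2, 3,5-XylMeOBIPHEP, an amine as hydride source) inserts into C3a–Br, the aryl–palladium bond adds to the β-carbon C3, and C2 is then protonated.
- In its favour: ring A is bought with its oxygens in place, which is structurally simpler than building it and is the better of the two plans on that point. The only chiral input is a catalyst. C2 of A2 is α to the ketone, so the trans arrangement is the thermodynamic one and corrects itself. A1 should be reachable by short condensation chemistry, so the sequence to A2 is probably equal or better on step economy.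
- Against it here: A1 is a trisubstituted enone with an α-aryl group and a bromide flanked by acyl and isopropoxy groups, more hindered than the β-monosubstituted chalcones on which this cyclisation is established. Insertion rate and enantioselectivity at C3 are therefore open, and β-hydride elimination in place of protonation would flatten both centres. A2 also still lacks C8: the benzylidene must be added to a hindered, enolisable C1 ketone by addition and dehydration or by olefination. That dehydration can choose either geometry of C1=C8 or the ring C1=C2 bond, which destroys C2.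
- Comparison: the chosen plan fixes the alkene geometry early and never creates it next to finished stereocentres, and it sets C2 and C3 by anti additions on a ring. The alternative has the mechanistically simpler key step (one organometallic cycle against a four-stage pericyclic cascade) and no photochemistry, but moves the hard decision to the end. Once C8 installation is counted the two are close in length.

Alternative 2: The cut is the C2–C3 bond between the two stereocentres. Benzhydrol A3 carries, ortho on ring A, an allylsilane (C2=C1 alkene, silicon on the stereogenic C8). BF3·OEt2 would ionise A3 at C3, the para-hydroxyaryl group carrying the charge, and the allylsilane would attack through C2 anti to silicon. This closes ring B, moves the double bond to C1=C8 and expels silicon, giving A4.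
- In its favour: one stereospecific event would create C2, C3 and the C1=C8 geometry together, where the chosen plan needs three operations; this is better. All three aryl rings are bought. A4 emerges with the C3 aryl phenol free, so a single BCl3 step finishes the synthesis, one step fewer after the key step; this is also better.
- Against it here: A3 needs a defined allylic, benzylic C–Si stereocentre and a trisubstituted C1=C2 alkene of defined geometry next to a crowded arene, and would probably cost more steps than are saved. Such α-aryl allylsilanes are prone to protodesilylation under the Lewis acid. The closure is 5-endo with respect to C1=C2. The chirality transfer rests on an open-chain conformational preference: the C8 aryl group must sit inside to give the E alkene, and the conformer with hydrogen inside would give the Z alkene and the opposite face at C2.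
- Comparison: the chosen plan relays stereochemistry on a five-membered ring by anti additions, a more predictable control element than an open-chain anti SE2' relay. The alternative is more convergent and shorter after its key step, but stakes enantiomeric purity and alkene geometry on one conformational bias.

Alternative 3: The cut is the C1–C7a bond. Aryl bromide A5, an open-chain compound that already holds C2 and C3 with their aryl groups and a C1≡C8 alkyne bearing the third aryl group, would be cyclised with zerovalent palladium (Pd(OAc)2, PPh3) and HCO2Na. Insertion into C7a–Br, syn 5-exo-dig addition of the aryl–palladium bond across the alkyne, and replacement of palladium on C8 by hydride would give A6.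
- In its favour: syn carbopalladation and reduction with retention place the C8 aryl group trans to C7a by mechanism, so the E geometry is made and not merely preserved through a photolysis; this is better than the chosen plan. Ring A is bought and the catalyst is simple. A6 needs only one deprotection step, one fewer at the end; this is also better.
- Against it here: the closure creates no stereocentre, so the anti C2/C3 pair must be built in open-chain A5 with no ring to direct it; the hard part of the problem is only moved upstream. C2–H of A5 is propargylic and benzylic and can undergo propargyl–allenyl isomerisation or epimerise under warm basic conditions. The bromide sits ortho to the bulky C3 substituent, which slows insertion. An aryl-substituted alkenyl–palladium bond can isomerise before reduction.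
- Comparison: both plans use a ring-forming key step that leaves C2 and C3 untouched, so they are equal there. The alternative's key step is the more dependable; the chosen plan's way to the stereocentres (two anti additions on a cyclopentenone) is the more dependable. Overall step counts should be similar.

Key step: step 11

Remark on the chemistry: 5 and 6 are assumed to be purchased (5 is sold in both enantiomeric forms), 10 is carried as both carbinol epimers because that centre is removed in step 4, and in step names Res = 3,5-diisopropoxyphenyl and Gua = 4-isopropoxy-3-methoxyphenyl.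

## Route

Step 1
Reactants: 1 5-bromoresorcinol
Product: 2 1-bromo-3,5-diisopropoxybenzene
Conditions: i-PrBr, K2CO3, DMF, 60 °C
Reagents that add atoms: 2-bromopropane, CC(C)Br
Why: Williamson ether synthesis on both phenols; isopropyl is chosen because BCl3 will later remove it while leaving aryl methyl ethers.

Step 2
Reactants: 3 4-bromo-2-methoxyphenol
Product: 4 4-bromo-1-isopropoxy-2-methoxybenzene
Conditions: i-PrBr, K2CO3, DMF, 60 °C
Reagents that add atoms: 2-bromopropane, CC(C)Br
Why: Williamson ether synthesis; the methyl ether is already the one required in the target.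

Step 3
Reactants: 2 1-bromo-3,5-diisopropoxybenzene; 5 (S)-4-(tert-butyldimethylsilyloxy)cyclopent-2-en-1-one; 6 4-isopropoxy-3-methoxybenzaldehyde
Product: 10 (2R,3R,4S)-4-(tert-butyldimethylsilyloxy)-3-Res-2-[hydroxy(Gua)methyl]cyclopentan-1-one (both carbinol epimers), via aryllithium 7 (not isolated), via diarylcuprate 8 (not isolated), via lithium enolate 9 (not isolated)
Conditions: 2, t-BuLi, Et2O, −78 °C; CuI, −40 °C; 5, −78 °C; then 6, −78 °C; sat. aq NH4Cl
Reagents that add atoms: none
Why: Bromine–lithium exchange and transmetalation give the lithium diarylcuprate, which adds to the enone of 5 anti to the silyloxy group (this sets the future C2), and the regiodefined enolate 9 is trapped by 6 at the carbon between the carbonyl and the new aryl centre, anti to that aryl group. This is the three-component conjugate addition–aldol coupling long used on 4-silyloxycyclopentenones in prostaglandin work. It is preferred to catalytic arylation of the parent cyclopentenone followed by dehydrogenation and basic aldol condensation, where neither the position of the new ring double bond nor the integrity of the γ-acidic centre is controlled.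

Step 4
Reactants: 10 (2R,3R,4S)-4-(tert-butyldimethylsilyloxy)-3-Res-2-[hydroxy(Gua)methyl]cyclopentan-1-one
Product: 12 (2E,3S,4S)-4-(tert-butyldimethylsilyloxy)-3-Res-2-(4-isopropoxy-3-methoxybenzylidene)cyclopentan-1-one, via mesylate 11 (not isolated)
Conditions: MsCl, Et3N, DMAP (cat.), CH2Cl2, 0 °C
Reagents that add atoms: none
Why: Mesylation of the β-hydroxy ketone and E1cB loss of methanesulfonate should give the conjugated benzylidene ketone as the E isomer (aryl group away from the carbonyl oxygen). The ring CH bearing Res is not conjugated to the carbonyl in 12, so the amine base does not endanger it.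

Step 5
Reactants: 12 (2E,3S,4S)-4-(tert-butyldimethylsilyloxy)-3-Res-2-(4-isopropoxy-3-methoxybenzylidene)cyclopentan-1-one
Product: 14 (4S,5E)-4-Res-5-(4-isopropoxy-3-methoxybenzylidene)cyclopent-2-en-1-one, via hydroxy ketone 13 (not isolated)
Conditions: AcOH/THF/H2O (3:1:1), 65 °C
Reagents that add atoms: none
Why: Aqueous acetic acid removes the silyl ether and the β-hydroxy ketone 13 dehydrates by acid-catalysed enolisation, the mild elimination known for β-hydroxycyclopentanones of the prostaglandin E type. Acid is used because the CH bearing Res becomes γ to the dienone carbonyl in 14 and would be deprotonated by amidine or alkoxide bases.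

Step 6
Reactants: 4 4-bromo-1-isopropoxy-2-methoxybenzene; 14 (4S,5E)-4-Res-5-(4-isopropoxy-3-methoxybenzylidene)cyclopent-2-en-1-one
Product: 18 (3R,4S,5E)-4-Res-3-Gua-5-(4-isopropoxy-3-methoxybenzylidene)cyclopent-1-en-1-yl trifluoromethanesulfonate, via aryllithium 15 (not isolated), via diarylcuprate 16 (not isolated), via lithium enolate 17 (not isolated)
Conditions: 4, t-BuLi, Et2O/THF, −78 °C; CuI, −40 °C; 14, −78 °C; then N-(5-chloropyridin-2-yl)triflimide, −78 → 0 °C; sat. aq NH4Cl
Reagents that add atoms: N-(5-chloropyridin-2-yl)-1,1,1-trifluoro-N-(trifluoromethylsulfonyl)methanesulfonamide, O=S(=O)(N(c1ccc(Cl)cn1)S(=O)(=O)C(F)(F)F)C(F)(F)F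
Why: The diarylcuprate should add to the unsubstituted endocyclic β-carbon of the cross-conjugated dienone in preference to the aryl-substituted, hindered exocyclic one, and anti to the neighbouring Res group, which sets the trans C2/C3 pair by substrate control. The enolate forms only towards the former α-carbon and is sulfonylated on oxygen (conjugate addition–enolate triflation), placing the triflate on the future C7a.

Step 7
Reactants: 18 (3R,4S,5E)-4-Res-3-Gua-5-(4-isopropoxy-3-methoxybenzylidene)cyclopent-1-en-1-yl trifluoromethanesulfonate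
Product: 20 1-[(3S,4S,5E)-4-Res-3-Gua-5-(4-isopropoxy-3-methoxybenzylidene)cyclopent-1-en-1-yl]ethan-1-one, via enol ether 19 (not isolated)
Conditions: CH2=C(OEt)SnBu3, Pd(PPh3)4 (cat.), LiCl, THF, 65 °C; then 1 M HCl, THF, 20 °C
Reagents that add atoms: tributyl(1-ethoxyvinyl)stannane, CCCC[Sn](CCCC)(CCCC)C(=C)OCC; water, O
Why: Stille coupling of the vinyl triflate (LiCl assists transmetalation) installs a 1-ethoxyvinyl group, and dilute acid hydrolyses enol ether 19 to the methyl ketone. The conditions are neutral and then mildly acidic, so neither stereocentre is at risk.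

Step 8
Reactants: 20 1-[(3S,4S,5E)-4-Res-3-Gua-5-(4-isopropoxy-3-methoxybenzylidene)cyclopent-1-en-1-yl]ethan-1-one
Product: 22 2-diazo-1-[(3S,4S,5E)-4-Res-3-Gua-5-(4-isopropoxy-3-methoxybenzylidene)cyclopent-1-en-1-yl]ethan-1-one, via trifluoroacetyl ketone 21 (not isolated)
Conditions: LiN(SiMe3)2, THF, −78 °C; CF3CO2CH2CF3; aq HCl work-up; then 4-AcNHC6H4SO2N3, Et3N, H2O (1 equiv), MeCN, 20 °C
Reagents that add atoms: 4-acetamidobenzenesulfonyl azide, CC(=O)Nc1ccc(cc1)S(=O)(=O)N=[N+]=[N-]
Why: Kinetic deprotonation of the methyl group and Claisen-type trifluoroacetylation activate that carbon, and Regitz-type diazo transfer with passage of the trifluoroacetyl group to the sulfonamide (detrifluoroacetylative diazo transfer) gives the diazomethyl ketone. This is preferred to acyl chloride plus diazomethane because diazoalkanes add to the conjugated double bond of unsaturated acyl chlorides, and it avoids diazomethane.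

Step 9
Reactants: 23 (trimethylsilyl)acetylene; 24 triisopropylsilyl trifluoromethanesulfonate
Product: 27 triisopropyl{[(trimethylsilyl)ethynyl]oxy}silane, via lithium acetylide 25 (not isolated), via lithium ynolate 26 (not isolated)
Conditions: n-BuLi, THF, −78 °C; t-BuOOLi (from t-BuOOH, LiN(SiMe3)2), −78 → 0 °C; then 24, −78 → 0 °C
Reagents that add atoms: tert-butyl hydroperoxide, CC(C)(C)OO
Why: The lithium acetylide is oxidised at carbon by lithium tert-butyl peroxide to the ynolate, and the bulky silyl triflate then reacts at oxygen and not carbon; this acetylide oxidation–O-silylation is the usual entry to triisopropylsilyloxyalkynes.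

Step 10
Reactants: 27 triisopropyl{[(trimethylsilyl)ethynyl]oxy}silane
Product: 28 (triisopropylsilyloxy)acetylene
Conditions: K2CO3 (cat.), MeOH, 0 °C; pentane extraction
Reagents that add atoms: none
Why: Methoxide attacks the unhindered trimethylsilyl group on the sp carbon (protodesilylation of an alkynylsilane), while the oxygen-bound triisopropylsilyl group is shielded; low temperature and catalytic base limit addition of methanol to the ynol ether.

Step 11
Reactants: 22 2-diazo-1-[(3S,4S,5E)-4-Res-3-Gua-5-(4-isopropoxy-3-methoxybenzylidene)cyclopent-1-en-1-yl]ethan-1-one; 28 (triisopropylsilyloxy)acetylene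
Product: 33 (1E,2S,3S)-2-Res-3-Gua-1-(4-isopropoxy-3-methoxybenzylidene)-6-(triisopropylsilyloxy)-2,3-dihydro-1H-inden-4-ol, via vinylketene 29 (not isolated), via cyclobutenone 30 (not isolated), via dienylketene 31 (not isolated), via cyclohexadienone 32 (not isolated)
Conditions: 28 (2.5 equiv), ClCH2CH2Cl (degassed), hν (440–450 nm LEDs), 20 °C; then 80 °C, dark
Reagents that add atoms: none
Why: Visible-light excitation of the diazocarbonyl n→π* band of 22 expels N2, and the Wolff shift moves C7a from the carbonyl carbon (C4) to the diazo carbon (C7), giving vinylketene 29. Its C4=C7 bond combines with the electron-rich alkyne 28 in a thermal [2+2] cycloaddition to 4-alkenylcyclobutenone 30, which opens by four-electron conrotatory cleavage to dienylketene 31. Ring A is then closed between C4 and C3a by a six-electron disrotatory electrocyclisation to cyclohexadienone 32, and enolisation gives the phenol; the heating period drives any remaining 30 through these two stages. This is the second-generation Danheiser benzannulation, known for unsaturated α-diazoketones with trialkylsilyloxyalkynes as a route to resorcinol monosilyl ethers. No stereocentre is created: C2 and C3 are sp3 spectators outside the pericyclic array and meet neither acid nor base. The step needs regioselectivity in the [2+2] event, which the polarisation of 28 supplies: its nucleophilic CH carbon bonds to the electrophilic ketene carbon C4, so oxygen ends on C6 and hydrogen on C5 and C7. It also needs the C1=C8 geometry to survive, which is addressed by irradiating only in the long-wavelength tail where the aryl diene of 22 and the stilbene-like chromophore of 33 should absorb little. The cross-conjugated C1=C8 bond cannot enter the electrocyclisation, because only C7a=C3a completes a linear triene with the ketene.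

Step 12
Reactants: 33 (1E,2S,3S)-2-Res-3-Gua-1-(4-isopropoxy-3-methoxybenzylidene)-6-(triisopropylsilyloxy)-2,3-dihydro-1H-inden-4-ol
Product: 34 (1E,2S,3S)-2-Res-3-Gua-1-(4-isopropoxy-3-methoxybenzylidene)-2,3-dihydro-1H-indene-4,6-diol
Conditions: Bu4NF, AcOH, THF, 0 °C
Reagents that add atoms: none
Why: Fluoride cleaves the aryl silyl ether, driven by Si–F bond formation; acetic acid buffers the phenoxide so the electron-rich resorcinol is not left as an air-sensitive anion, and isopropyl and methyl ethers are inert.

Step 13
Reactants: 34 (1E,2S,3S)-2-Res-3-Gua-1-(4-isopropoxy-3-methoxybenzylidene)-2,3-dihydro-1H-indene-4,6-diol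
Product: 35 gnetulin
Conditions: BCl3, CH2Cl2, −78 → 0 °C; then H2O
Reagents that add atoms: none
Why: BCl3 coordinates the ether oxygens and the secondary isopropyl groups leave as 2-chloropropane at or below 0 °C, conditions under which aryl methyl ethers are retained; aqueous work-up frees the phenols. Low temperature and short exposure are meant to prevent protonation of C1=C8 and closure by the C2 aryl ring; neither stereocentre is touched.

## Compound list

1 | 5-bromobenzene-1,3-diol (5-bromoresorcinol) | Oc1cc(O)cc(Br)c1 | starting material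
2 | 1-bromo-3,5-diisopropoxybenzene | CC(C)Oc1cc(Br)cc(OC(C)C)c1 | intermediate
3 | 4-bromo-2-methoxyphenol | COc1cc(Br)ccc1O | starting material
4 | 4-bromo-1-isopropoxy-2-methoxybenzene | COc1cc(Br)ccc1OC(C)C | intermediate
5 | (S)-4-(tert-butyldimethylsilyloxy)cyclopent-2-en-1-one | O=C1C=C[C@@H](O[Si](C)(C)C(C)(C)C)C1 | starting material
6 | 4-isopropoxy-3-methoxybenzaldehyde | COc1cc(C=O)ccc1OC(C)C | starting material
7 | (3,5-diisopropoxyphenyl)lithium | [Li]c1cc(OC(C)C)cc(OC(C)C)c1 | intermediate
8 | lithium bis(3,5-diisopropoxyphenyl)cuprate | [Li+].CC(C)Oc1cc([Cu-]c2cc(OC(C)C)cc(OC(C)C)c2)cc(OC(C)C)c1 | intermediate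
9 | lithium (3R,4S)-4-(tert-butyldimethylsilyloxy)-3-(3,5-diisopropoxyphenyl)cyclopent-1-en-1-olate | [Li]OC1=C[C@H](c2cc(OC(C)C)cc(OC(C)C)c2)[C@@H](O[Si](C)(C)C(C)(C)C)C1 | intermediate
10 | (2R,3R,4S)-4-(tert-butyldimethylsilyloxy)-3-(3,5-diisopropoxyphenyl)-2-[hydroxy(4-isopropoxy-3-methoxyphenyl)methyl]cyclopentan-1-one, both carbinol epimers | O=C1C[C@H](O[Si](C)(C)C(C)(C)C)[C@@H](c2cc(OC(C)C)cc(OC(C)C)c2)[C@@H]1C(O)c1ccc(OC(C)C)c(OC)c1 | intermediate
11 | methanesulfonate of 10 at the carbinol oxygen, (2R,3R,4S) | O=C1C[C@H](O[Si](C)(C)C(C)(C)C)[C@@H](c2cc(OC(C)C)cc(OC(C)C)c2)[C@@H]1C(OS(C)(=O)=O)c1ccc(OC(C)C)c(OC)c1 | intermediate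
12 | (2E,3S,4S)-4-(tert-butyldimethylsilyloxy)-3-(3,5-diisopropoxyphenyl)-2-(4-isopropoxy-3-methoxybenzylidene)cyclopentan-1-one | O=C1C[C@H](O[Si](C)(C)C(C)(C)C)[C@@H](c2cc(OC(C)C)cc(OC(C)C)c2)/C1=C\c1ccc(OC(C)C)c(OC)c1 | intermediate
13 | (2E,3S,4S)-3-(3,5-diisopropoxyphenyl)-4-hydroxy-2-(4-isopropoxy-3-methoxybenzylidene)cyclopentan-1-one | O=C1C[C@H](O)[C@@H](c2cc(OC(C)C)cc(OC(C)C)c2)/C1=C\c1ccc(OC(C)C)c(OC)c1 | intermediate
14 | (4S,5E)-4-(3,5-diisopropoxyphenyl)-5-(4-isopropoxy-3-methoxybenzylidene)cyclopent-2-en-1-one | O=C1C=C[C@@H](c2cc(OC(C)C)cc(OC(C)C)c2)/C1=C\c1ccc(OC(C)C)c(OC)c1 | intermediate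
15 | (4-isopropoxy-3-methoxyphenyl)lithium | [Li]c1ccc(OC(C)C)c(OC)c1 | intermediate
16 | lithium bis(4-isopropoxy-3-methoxyphenyl)cuprate | [Li+].COc1cc([Cu-]c2ccc(OC(C)C)c(OC)c2)ccc1OC(C)C | intermediate
17 | lithium (3R,4S,5E)-4-(3,5-diisopropoxyphenyl)-3-(4-isopropoxy-3-methoxyphenyl)-5-(4-isopropoxy-3-methoxybenzylidene)cyclopent-1-en-1-olate | [Li]OC1=C[C@H](c2ccc(OC(C)C)c(OC)c2)[C@@H](c2cc(OC(C)C)cc(OC(C)C)c2)/C1=C\c1ccc(OC(C)C)c(OC)c1 | intermediate
18 | (3R,4S,5E)-4-(3,5-diisopropoxyphenyl)-3-(4-isopropoxy-3-methoxyphenyl)-5-(4-isopropoxy-3-methoxybenzylidene)cyclopent-1-en-1-yl trifluoromethanesulfonate | O=S(=O)(OC1=C[C@H](c2ccc(OC(C)C)c(OC)c2)[C@@H](c2cc(OC(C)C)cc(OC(C)C)c2)/C1=C\c1ccc(OC(C)C)c(OC)c1)C(F)(F)F | intermediate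
19 | (3S,4S,5E)-4-(3,5-diisopropoxyphenyl)-1-(1-ethoxyethenyl)-3-(4-isopropoxy-3-methoxyphenyl)-5-(4-isopropoxy-3-methoxybenzylidene)cyclopent-1-ene | CCOC(=C)C1=C[C@H](c2ccc(OC(C)C)c(OC)c2)[C@@H](c2cc(OC(C)C)cc(OC(C)C)c2)/C1=C\c1ccc(OC(C)C)c(OC)c1 | intermediate
20 | 1-[(3S,4S,5E)-4-(3,5-diisopropoxyphenyl)-3-(4-isopropoxy-3-methoxyphenyl)-5-(4-isopropoxy-3-methoxybenzylidene)cyclopent-1-en-1-yl]ethan-1-one | CC(=O)C1=C[C@H](c2ccc(OC(C)C)c(OC)c2)[C@@H](c2cc(OC(C)C)cc(OC(C)C)c2)/C1=C\c1ccc(OC(C)C)c(OC)c1 | intermediate
21 | 4,4,4-trifluoro-1-[(3S,4S,5E)-4-(3,5-diisopropoxyphenyl)-3-(4-isopropoxy-3-methoxyphenyl)-5-(4-isopropoxy-3-methoxybenzylidene)cyclopent-1-en-1-yl]butane-1,3-dione | O=C(CC(=O)C(F)(F)F)C1=C[C@H](c2ccc(OC(C)C)c(OC)c2)[C@@H](c2cc(OC(C)C)cc(OC(C)C)c2)/C1=C\c1ccc(OC(C)C)c(OC)c1 | intermediate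
22 | 2-diazo-1-[(3S,4S,5E)-4-(3,5-diisopropoxyphenyl)-3-(4-isopropoxy-3-methoxyphenyl)-5-(4-isopropoxy-3-methoxybenzylidene)cyclopent-1-en-1-yl]ethan-1-one | [N-]=[N+]=CC(=O)C1=C[C@H](c2ccc(OC(C)C)c(OC)c2)[C@@H](c2cc(OC(C)C)cc(OC(C)C)c2)/C1=C\c1ccc(OC(C)C)c(OC)c1 | intermediate
23 | ethynyl(trimethyl)silane, (trimethylsilyl)acetylene | C#C[Si](C)(C)C | starting material
24 | triisopropylsilyl trifluoromethanesulfonate | CC(C)[Si](OS(=O)(=O)C(F)(F)F)(C(C)C)C(C)C | starting material
25 | lithium (trimethylsilyl)acetylide | [Li]C#C[Si](C)(C)C | intermediate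
26 | lithium 2-(trimethylsilyl)ethynolate | [Li]OC#C[Si](C)(C)C | intermediate
27 | triisopropyl{[(trimethylsilyl)ethynyl]oxy}silane | C[Si](C)(C)C#CO[Si](C(C)C)(C(C)C)C(C)C | intermediate
28 | (triisopropylsilyloxy)acetylene | C#CO[Si](C(C)C)(C(C)C)C(C)C | intermediate
29 | 2-[(3S,4S,5E)-4-(3,5-diisopropoxyphenyl)-3-(4-isopropoxy-3-methoxyphenyl)-5-(4-isopropoxy-3-methoxybenzylidene)cyclopent-1-en-1-yl]ethen-1-one (vinylketene) | O=C=CC1=C[C@H](c2ccc(OC(C)C)c(OC)c2)[C@@H](c2cc(OC(C)C)cc(OC(C)C)c2)/C1=C\c1ccc(OC(C)C)c(OC)c1 | intermediate
30 | 4-[(3S,4S,5E)-4-(3,5-diisopropoxyphenyl)-3-(4-isopropoxy-3-methoxyphenyl)-5-(4-isopropoxy-3-methoxybenzylidene)cyclopent-1-en-1-yl]-3-(triisopropylsilyloxy)cyclobut-2-en-1-one, both epimers at the cyclobutenone sp3 carbon | O=C3C=C(O[Si](C(C)C)(C(C)C)C(C)C)C3C1=C[C@H](c2ccc(OC(C)C)c(OC)c2)[C@@H](c2cc(OC(C)C)cc(OC(C)C)c2)/C1=C\c1ccc(OC(C)C)c(OC)c1 | intermediate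
31 | (3E)-4-[(3S,4S,5E)-4-(3,5-diisopropoxyphenyl)-3-(4-isopropoxy-3-methoxyphenyl)-5-(4-isopropoxy-3-methoxybenzylidene)cyclopent-1-en-1-yl]-3-(triisopropylsilyloxy)buta-1,3-dien-1-one (dienylketene) | O=C=C/C(O[Si](C(C)C)(C(C)C)C(C)C)=C\C1=C[C@H](c2ccc(OC(C)C)c(OC)c2)[C@@H](c2cc(OC(C)C)cc(OC(C)C)c2)/C1=C\c1ccc(OC(C)C)c(OC)c1 | intermediate
32 | 3a-H cyclohexa-2,4-dienone tautomer of 33 (1,2,3,3a-tetrahydro-4H-inden-4-one; C2 and C3 arranged as in 33, C3a as formed) | O=C1C=C(O[Si](C(C)C)(C(C)C)C(C)C)C=C2C1[C@H](c1ccc(OC(C)C)c(OC)c1)[C@@H](c1cc(OC(C)C)cc(OC(C)C)c1)/C2=C\c1ccc(OC(C)C)c(OC)c1 | intermediate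
33 | (1E,2S,3S)-2-(3,5-diisopropoxyphenyl)-3-(4-isopropoxy-3-methoxyphenyl)-1-(4-isopropoxy-3-methoxybenzylidene)-6-(triisopropylsilyloxy)-2,3-dihydro-1H-inden-4-ol | COc1cc(/C=C2/c3cc(O[Si](C(C)C)(C(C)C)C(C)C)cc(O)c3[C@H](c3ccc(OC(C)C)c(OC)c3)[C@H]2c2cc(OC(C)C)cc(OC(C)C)c2)ccc1OC(C)C | intermediate
34 | (1E,2S,3S)-2-(3,5-diisopropoxyphenyl)-3-(4-isopropoxy-3-methoxyphenyl)-1-(4-isopropoxy-3-methoxybenzylidene)-2,3-dihydro-1H-indene-4,6-diol | COc1cc(/C=C2/c3cc(O)cc(O)c3[C@H](c3ccc(OC(C)C)c(OC)c3)[C@H]2c2cc(OC(C)C)cc(OC(C)C)c2)ccc1OC(C)C | intermediate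
35 | gnetulin, (1E,2S,3S)-2-(3,5-dihydroxyphenyl)-3-(4-hydroxy-3-methoxyphenyl)-1-(4-hydroxy-3-methoxybenzylidene)-2,3-dihydro-1H-indene-4,6-diol | COc1cc(/C=C2/c3cc(O)cc(O)c3[C@H](c3ccc(O)c(OC)c3)[C@H]2c2cc(O)cc(O)c2)ccc1O | target

## Step count and least certain steps

Total: 13 steps. Longest linear sequence: 10 steps (steps 1, 3, 4, 5, 6, 7, 8, 11, 12, 13).

Step 11 (key step). The likeliest failures are E/Z isomerisation of C1=C8 and diversion of the excited diazoketone into carbene reactions (cyclopropenation, C–H insertion) in place of the Wolff shift. Both would arise because the diazocarbonyl group is conjugated with the aryl diene and shares its excited state. The fallback avoids light. From 18, palladium-catalysed coupling with BrZnCH2CO2Et (Pd(PPh3)4, THF) would give ethyl ester F1; LiOH would give acid F2 and (COCl)2 the acid chloride F3. Slow addition of F3 to Et3N and 28 in toluene at 80 °C would generate the same vinylketene 29 by dehydrochlorination in the dark, and the cascade would rejoin the route at 33.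

Step 3. The likeliest failures are proton transfer in enolate 9 or in the aldolate followed by expulsion of the silyloxy group, reversal of the aldol addition on warming, and a sluggish reaction of the copper-bound enolate with 6. Fallback: from 2 and 5, the same cuprate addition run with Me3SiCl present would give silyl enol ether F4, which is isolated. A Mukaiyama aldol addition of F4 to 6 (BF3·OEt2, CH2Cl2, −78 °C) then forms the C1–C8 bond without a basic enolate and rejoins the route at 10.

Step 6. The likeliest failures are attack at the exocyclic β-carbon C8, proton abstraction at C2 (erosion of enantiomeric purity through the dienolate), and incomplete O-sulfonylation of the copper-bound enolate. Fallback: from 4, bromine–lithium exchange (n-BuLi) and B(Oi-Pr)3 would give boronic acid F5. Rhodium-catalysed 1,4-addition of F5 to 14 ([Rh(OH)(C8H12)]2, dioxane/H2O, 20 °C; C8H12 = cycloocta-1,5-diene) would give ketone F6 under nearly neutral conditions, with the same anti approach expected. F6 has a single enolisable position, so KN(SiMe3)2 and the same triflimide at −78 °C would return to 18.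

Step 8. The likeliest failures are deprotonation at C3–H in place of the methyl group (epimerisation at C3 or migration of the ring double bond) and incomplete trifluoroacetylation. Fallback: from 18, hydroxycarbonylation (Pd(OAc)2, PPh3, CO, KOAc, DMF/H2O) would give acid F7, (COCl)2 the acid chloride F8, and Me3SiCHN2 (MeCN/THF, 0 °C) would acylate to 22. This is held in reserve because diazoalkanes can add to the conjugated alkene of an unsaturated acyl chloride.

Step 10. The likeliest failures are methoxide attack at the oxygen-bound silicon, base-catalysed addition of methanol to the ynol ether, and loss of the volatile product on concentration. Fallback: from 24, monolithium acetylide (acetylene, n-BuLi, THF, −78 °C) would be oxidised with t-BuOOLi to lithium ethynolate F9, which 24 would silylate on oxygen to give 28 directly. Disproportionation of the unsubstituted acetylide on warming is the reason this is not the first choice.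

## Further compounds

F1 | step 11 | ethyl 2-[(3S,4S,5E)-4-(3,5-diisopropoxyphenyl)-3-(4-isopropoxy-3-methoxyphenyl)-5-(4-isopropoxy-3-methoxybenzylidene)cyclopent-1-en-1-yl]acetate | CCOC(=O)CC1=C[C@H](c2ccc(OC(C)C)c(OC)c2)[C@@H](c2cc(OC(C)C)cc(OC(C)C)c2)/C1=C\c1ccc(OC(C)C)c(OC)c1
F2 | step 11 | 2-[(3S,4S,5E)-4-(3,5-diisopropoxyphenyl)-3-(4-isopropoxy-3-methoxyphenyl)-5-(4-isopropoxy-3-methoxybenzylidene)cyclopent-1-en-1-yl]acetic acid | OC(=O)CC1=C[C@H](c2ccc(OC(C)C)c(OC)c2)[C@@H](c2cc(OC(C)C)cc(OC(C)C)c2)/C1=C\c1ccc(OC(C)C)c(OC)c1
F3 | step 11 | 2-[(3S,4S,5E)-4-(3,5-diisopropoxyphenyl)-3-(4-isopropoxy-3-methoxyphenyl)-5-(4-isopropoxy-3-methoxybenzylidene)cyclopent-1-en-1-yl]acetyl chloride | ClC(=O)CC1=C[C@H](c2ccc(OC(C)C)c(OC)c2)[C@@H](c2cc(OC(C)C)cc(OC(C)C)c2)/C1=C\c1ccc(OC(C)C)c(OC)c1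
F4 | step 3 | {[(3R,4S)-4-(tert-butyldimethylsilyloxy)-3-(3,5-diisopropoxyphenyl)cyclopent-1-en-1-yl]oxy}trimethylsilane | C[Si](C)(C)OC1=C[C@H](c2cc(OC(C)C)cc(OC(C)C)c2)[C@@H](O[Si](C)(C)C(C)(C)C)C1
F5 | step 6 | (4-isopropoxy-3-methoxyphenyl)boronic acid | COc1cc(B(O)O)ccc1OC(C)C
F6 | step 6 | (2E,3S,4S)-3-(3,5-diisopropoxyphenyl)-4-(4-isopropoxy-3-methoxyphenyl)-2-(4-isopropoxy-3-methoxybenzylidene)cyclopentan-1-one | O=C1C[C@H](c2ccc(OC(C)C)c(OC)c2)[C@@H](c2cc(OC(C)C)cc(OC(C)C)c2)/C1=C\c1ccc(OC(C)C)c(OC)c1
F7 | step 8 | (3S,4S,5E)-4-(3,5-diisopropoxyphenyl)-3-(4-isopropoxy-3-methoxyphenyl)-5-(4-isopropoxy-3-methoxybenzylidene)cyclopent-1-ene-1-carboxylic acid | OC(=O)C1=C[C@H](c2ccc(OC(C)C)c(OC)c2)[C@@H](c2cc(OC(C)C)cc(OC(C)C)c2)/C1=C\c1ccc(OC(C)C)c(OC)c1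
F8 | step 8 | (3S,4S,5E)-4-(3,5-diisopropoxyphenyl)-3-(4-isopropoxy-3-methoxyphenyl)-5-(4-isopropoxy-3-methoxybenzylidene)cyclopent-1-ene-1-carbonyl chloride | ClC(=O)C1=C[C@H](c2ccc(OC(C)C)c(OC)c2)[C@@H](c2cc(OC(C)C)cc(OC(C)C)c2)/C1=C\c1ccc(OC(C)C)c(OC)c1
F9 | step 10 | lithium ethynolate | [Li]OC#C
A1 | alternative 1 | (E)-1-(2-bromo-3,5-diisopropoxyphenyl)-2-(3,5-diisopropoxyphenyl)-3-(4-isopropoxy-3-methoxyphenyl)prop-2-en-1-one | O=C(c1cc(OC(C)C)cc(OC(C)C)c1Br)/C(c1cc(OC(C)C)cc(OC(C)C)c1)=C/c1ccc(OC(C)C)c(OC)c1
A2 | alternative 1 | (2S,3S)-2-(3,5-diisopropoxyphenyl)-4,6-diisopropoxy-3-(4-isopropoxy-3-methoxyphenyl)indan-1-one | O=C1c2cc(OC(C)C)cc(OC(C)C)c2[C@H](c2ccc(OC(C)C)c(OC)c2)[C@H]1c1cc(OC(C)C)cc(OC(C)C)c1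
A3 | alternative 2 | {2-[(1E,3R)-3-[dimethyl(phenyl)silyl]-1-(3,5-diisopropoxyphenyl)-3-(4-isopropoxy-3-methoxyphenyl)prop-1-en-2-yl]-4,6-diisopropoxyphenyl}(4-hydroxy-3-methoxyphenyl)methanol, either carbinol epimer, C8 drawn for anti attack with the aryl group inside | OC(c1ccc(O)c(OC)c1)c1c(OC(C)C)cc(OC(C)C)cc1/C(=C\c1cc(OC(C)C)cc(OC(C)C)c1)[C@H]([Si](C)(C)c1ccccc1)c1ccc(OC(C)C)c(OC)c1
A4 | alternative 2 | gnetulin penta(isopropyl ether) with the free phenol on the C3 aryl group, (1E,2S,3S) | COc1cc(/C=C2/c3cc(OC(C)C)cc(OC(C)C)c3[C@H](c3ccc(O)c(OC)c3)[C@H]2c2cc(OC(C)C)cc(OC(C)C)c2)ccc1OC(C)C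
A5 | alternative 3 | (1S,2S)-1-(2-bromo-4,6-diisopropoxyphenyl)-2-(3,5-diisopropoxyphenyl)-1,4-bis(4-isopropoxy-3-methoxyphenyl)but-3-yne | Brc1cc(OC(C)C)cc(OC(C)C)c1[C@H](c1ccc(OC(C)C)c(OC)c1)[C@H](C#Cc1ccc(OC(C)C)c(OC)c1)c1cc(OC(C)C)cc(OC(C)C)c1
A6 | alternative 3 | gnetulin hexa(isopropyl ether), (1E,2S,3S) | COc1cc(/C=C2/c3cc(OC(C)C)cc(OC(C)C)c3[C@H](c3ccc(OC(C)C)c(OC)c3)[C@H]2c2cc(OC(C)C)cc(OC(C)C)c2)ccc1OC(C)C
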